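The earlier runs and the new flask are simulated for an exercise, noise included.

Count partner before trusting any curve: each product takes one partner, so the readings say how much of its charge has gone.

common to all: partner 0.915 M; precatalyst 15 mM; added ligand 15 mM

| charge | left-handed substrate | right-handed substrate | remark | time |
|---|---|---|---|---|
| winter | 0.41 M | 0.41 M | run made earlier |  |
| spring | 0.92 M | 0.92 M | run made earlier |  |
| flask | 0.61 M | 0.61 M |  | 6.0 h |

| run | time / h | left-handed product / % | right-handed product / % | left-handed substrate / % |
|---|---|---|---|---|
| winter | 0.667 | 2.4 | 0.8 | 47.2 |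
| winter | 1.33 | 7.0 | 0.2 | 40.9 |
| winter | 2.00 | 13.9 | 2.1 | 33.7 |
| winter | 3.00 | 21.1 | 2.5 | 26.2 |
| winter | 4.00 | 27.6 | 4.3 | 22.0 |
| spring | 0.250 | 0 | 0 | 49.0 |
| spring | 0.500 | 1.8 | 0 | 48.6 |
| spring | 1.00 | 4.3 | 1.1 | 47.2 |
| spring | 2.00 | 7.6 | 0 | 42.0 |
| spring | 4.00 | 15.3 | 2.8 | 34.8 |

(readings scatter by 1 percentage point)

- excess of left-handed product over right-handed product in the product at 8.0 min
- excess of left-handed product over right-handed product in the product at 6.0 h
- part of the left-handed substrate and right-handed substrate charged together that has reacted at 6.0 h

- free catalyst is single-handed; left-handed substrate and right-handed substrate are mirror images of each other, charged as a racemate, each of them at the stated concentration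
- the analysis behind the earlier runs scatters by 1 percentage point, standard deviation
- steps under discussion: precatalyst -> free catalyst; partner + catalyst intermediate B -> free catalyst + right-handed product; partner + catalyst intermediate A -> free catalyst + left-handed product; free catalyst + added ligand <-> idle complex; free catalyst + left-handed substrate <-> catalyst intermediate A; free catalyst + right-handed substrate <-> catalyst intermediate B
- an excess is the difference of the two amounts in percent of their sum
- an excess is below zero if the other one leads

By 4.00 h the readings put the partner spent at 28.6% of its charge in the winter run and 36.4% in the spring run. Spring holds 2.24 times the substrate but reads 1.27 times the partner spent, so as a working assumption we take a first-order fall in partner. Winter then gives 0.0842 h⁻¹ and spring 0.113 h⁻¹. Their mean, 0.0987 h⁻¹, is our partner clock, the logarithm of charged over remaining partner per hour, a pseudo-first-order constant at this catalyst charge. The spring figure stands above the winter one, and the mean hides that, so this is our weak link. Run to 6.0 h, the clock leaves 55.3% of the flask's partner, and the product then takes 33.5% of the substrates charged. We commit to that figure.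

The forecast gives 78% at 8.0 min, 72% at 6.0 h and 32% reacted, reasoning that “the catalyst is saturated with substrate”; its reacted part lies below ours.

The flask gives 89.1%, 76.2% and 33.6%.

    precatalyst → free catalyst (k = 3.70 × 10⁻⁴ s⁻¹)
    partner + catalyst intermediate B → free catalyst + right-handed product (k = 3.20 × 10⁻⁴ M⁻¹ s⁻¹)
    partner + catalyst intermediate A → free catalyst + left-handed product (k = 0.0160 M⁻¹ s⁻¹)
    free catalyst + added ligand ⇌ idle complex, settled at all times (K = 18.0 M⁻¹)
    free catalyst + left-handed substrate ⇌ catalyst intermediate A (K = 3.10 M⁻¹, k = 0.820 M⁻¹ s⁻¹)
    free catalyst + right-handed substrate ⇌ catalyst intermediate B (K = 15.0 M⁻¹, k = 0.0880 M⁻¹ s⁻¹)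

The flask keeps 57% of its partner at 6.00 h, so the reforged clock reads 0.0947 h⁻¹, between winter and spring. At 2.52 h the flask's partner goes to left-handed product 7.7 times as fast as to right-handed, an excess of 77.1% in what is being made at that moment, whereas the product gathered by 8.0 min stands at 89.1%. In the neighbour flask with 0.0090 M of precatalyst, the clock scaled by catalyst charge leaves 70.1% of the partner and 22.4% reacted; the computed neighbour has 68% and 24.3%.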